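## Structural features

The target is one oxolane (tetrahydrofuran) ring, O1–C2–C3–C4–C5, with a 4-hydroxy-3,5-dimethoxyphenyl ring on each carbon next to oxygen (C2, C5) and a methyl group on each of the other two (C3, C4). The halves are related by a twofold axis through O1 and the midpoint of C3–C4. All four ring carbons are contiguous stereocentres, all S: every vicinal pair is trans and the two aryl rings are trans across O1. The two benzylic C–O bonds are the fragile part, since para-oxygen donation lets them ionise under acid and exposes them to hydrogenolysis; the phenols are oxidisable and travel as benzyl ethers. That lability is also useful, because C2 and C5 can be equilibrated under acid to the trans positions. C3 and C4 cannot be corrected once both carry methyl groups, so their threo relationship and absolute configuration are the real difficulty. The key step uses the fact that C3 and C4 can be the β- and α-carbons of an enoate whose γ-carbon is the oxygenated benzylic C2, while C5 is an aryl aldehyde carbon; the C4 methyl is carried as the ester, which keeps C4 enolisable. (C2–C5 always mean these target positions; Ar is 4-(benzyloxy)-3,5-dimethoxyphenyl; systematic names use their own locants.)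

## Logic of the disconnections

19 is traced to 18 by cutting the two phenolic O–CH2Ph bonds. The phenols must stay masked through organometallic, hydride and Lewis-acid steps, and a benzyl ether also acts as the para donor that stabilises the benzylic cations used later. The forward step must cleave aryl benzyl ethers without opening the ring benzylic C–O bonds.

18 is traced to 17 without cutting a bond: only C5 is inverted. The all-trans isomer is the thermodynamic one and C5 is a benzylic ether carbon, so its configuration can be left open earlier. The forward step needs reversible ionisation that re-closes rather than eliminates.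

17 is traced through 16 and 15 to 14 by returning the C4 methyl to CH2OSO2Me, CH2OH and CO2Me. A carbonyl on C4 supplies the aldol handle and keeps C4 correctable. The forward steps need hydride reagents that spare benzyl ethers and the cyclic ether.

14 is traced to 12 (through 13) by inverting C4 only. The aldol can only place the ester cis to the C3 methyl, so an inversion has to be planned. The forward step relies on facial discrimination in protonating a ring enolate flanked by methyl on one face and aryl on the other.

12 is traced to 11 by cutting O1–C5. C5 is an ionisable para-alkoxybenzylic carbinol, while the C2–O bond is kept, so C2 retains its configuration. The ring becomes an open chain whose C5 configuration is irrelevant. The forward step must ionise C5 without elimination or lactonisation.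

11 is traced to 8, 3 and a methyl cuprate (through 10 and 9) by cutting C3–CH3 and C4–C5. This reduces a four-carbon stereotetrad to one stereocentre in 8 and an achiral aldehyde. The forward step must add methyl anti to the C2 oxygen; C4 and C5 need not be right.

8 is traced through 7 to 6 by removing the silyl group and returning the (E)-alkene to an alkyne. A propargylic alcohol gives both the stereocentre and, by trans hydride addition, the alkene geometry. The forward reduction must be E-selective and leave the ester alone.

6 is traced to 3 and 4 (through 5) by cutting the C2–alkyne bond. This is the only stereocentre set by a catalyst; all others are relayed from it. The forward step needs enantioface control at an electron-rich aryl aldehyde.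

3 is traced to 1 and 2 by cutting the O–benzyl bond, a routine phenol alkylation.

## Other disconnections considered

Alternative 1: The cut is C2–C3 and C4–C5, so that O1, C2 and C5 come from the trans-diaryloxirane A2 (the racemate serves, since the ylide is planar) and C3–C4 from the crotonoyl oxazolidinone A3. In the forward key step light cleaves the oxirane C–C bond to a carbonyl ylide, which adds across the alkene of A3 to give cycloadduct A1.
- In its favour: the ring and both C–C bonds form in one step from two simple partners. The (E)-alkene transfers its geometry into the 3,4-trans relationship; this is better than the chosen plan, where C4 emerges cis and costs an extra step. Disrotatory photochemical opening of a trans-oxirane should give the ylide that maps onto the 2,5-trans adduct.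
- Against it here: an electron-rich oxirane can fragment by C–O cleavage and the ylide can isomerise. The auxiliary must choose between faces and between two all-trans/cis,cis approach modes without chelation, so up to four isomers are possible. That facial choice would be the only source of absolute configuration at the non-correctable C3 and C4.
- Comparison: in structure the two plans are equal in carrying the C4 methyl as a carbonyl group, and equal in being able to repair C2 and C5 by acid. In mechanism the chosen plan relays configuration by polar, substrate-controlled steps from one catalytic event, which is more predictable than a photochemical cycloaddition. In step economy A1 could be reached in about four steps from 3 and finished in about four more, against twelve, so the alternative is better on count.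

Alternative 2: The cut is the two C–aryl bonds, giving the redox-active diester A5 and the arylzinc chloride A6. In the forward key step each ester of A5 loses CO2 under NiCl2·glyme with a bipyridine ligand, and each α-oxy radical is arylated by A6, giving A4, which is identical with 18.
- In its favour: the threo C3/C4 unit is already present in A5, and the product is one step from the target, which is better than the chosen end-game. C2 and C5 would be set by capture trans to the neighbouring methyl and remain correctable by acid, equal to the chosen plan.
- Against it here: enantiopure A5 is not an article of commerce, and making it poses the same threo-dimethyl problem plus 2,5-functionalisation. Two radical couplings on one molecule multiply losses from protodecarboxylation and homocoupling.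
- Comparison: in structure it moves the hard part into the starting material rather than solving it. In mechanism the radical couplings carry no stereochemical memory, which is harmless at C2/C5 but gives no help with C3/C4. In step economy it is shorter after the key step, but probably not overall once A5 is counted.

Alternative 3: The cut is O1–C5 and C4–C5, with C5 as a carbene carbon from the aryldiazomethane A8 and O1, C2, C3, C4 from the enone A9. In the forward key step a copper carbene (CuOTf, chiral bis(oxazoline) ligand) adds to the enone oxygen and the carbonyl ylide closes by 1,5-electrocyclisation to dihydrofuran A7.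
- In its favour: a catalyst sets C4, a non-correctable centre, together with the ring and the trans C4/C5 relationship; this is better than the chosen key step, which closes no ring. A8 and A9 are each about two steps from 3, so it is also better on count.
- Against it here: A8 is a thermally labile, hazardous donor diazo compound, and the established annulation uses acceptor diazo esters, so cyclopropanation and carbene dimerisation are likely to compete. A7 must then be reduced across a tetrasubstituted C2=C3 enol ether, setting C3 trans to C4 with nothing to correct C3 afterwards.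
- Comparison: both plans have one doubtful non-benzylic centre, but in the chosen plan that centre (C4) stays enolisable, which is the stronger position. Both rely equally on acid equilibration for the benzylic centres.

Key step: step 5

Assumption: in step 2 (S)-BINOL is taken to direct the alkynyl group to the Si face of 3, as in related BINOL/Ti(OiPr)4 additions to aryl aldehydes; if the sense is the reverse, (R)-BINOL is used and nothing else changes.

Remark: the aldol adduct 11 is drawn with the ester-bearing carbon opposite to the target arrangement, because that is what the enolate model predicts (step 5); steps 7 and 11 repair C4 and C5.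

## Route

Step 1
Reactants: 1 syringaldehyde; 2 benzyl bromide
Product: 3 4-(benzyloxy)-3,5-dimethoxybenzaldehyde
Conditions: K2CO3, DMF, 60 °C
Reagents that add atoms: none
Why: Williamson etherification of the phenoxide; the aldehyde is inert to K2CO3, and the benzyl ether later serves as the para donor for the C5 cation and is removed last.

Step 2
Reactants: 3 4-(benzyloxy)-3,5-dimethoxybenzaldehyde; 4 methyl propiolate
Product: 6 methyl (R)-4-Ar-4-hydroxybut-2-ynoate, via alkynylzinc 5 (not isolated)
Conditions: Et2Zn, (S)-BINOL (40 mol %), HMPA, CH2Cl2, rt; Ti(OiPr)4; then 3, rt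
Reagents that add atoms: none
Why: Catalytic enantioselective alkynylzinc addition to an aryl aldehyde under BINOL/Ti(OiPr)4 is established for methyl propiolate; Si-face delivery sets the future C2 centre, which is R here only because the alkynyl branch outranks aryl.

Step 3
Reactants: 6 methyl (R)-4-Ar-4-hydroxybut-2-ynoate
Product: 7 methyl (S,E)-4-Ar-4-hydroxybut-2-enoate
Conditions: NaAlH2(OCH2CH2OMe)2, THF, −72 °C; aq. KNaC4H4O6 (tartrate) work-up
Reagents that add atoms: none
Why: Alkoxide-directed trans-hydroalumination of a γ-hydroxy ynoate at low temperature gives the (E)-enoate on protonolysis without reducing the ester; the stereocentre is untouched and becomes S only through the change in CIP ranking.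

Step 4
Reactants: 7 methyl (S,E)-4-Ar-4-hydroxybut-2-enoate
Product: 8 methyl (S,E)-4-Ar-4-[(tert-butyldimethylsilyl)oxy]but-2-enoate
Conditions: TBSCl, imidazole, DMF, 0 °C → rt
Reagents that add atoms: tert-butyldimethylsilyl chloride, CC(C)(C)[Si](C)(C)Cl
Why: Standard silylation with a mild base that should not isomerise the γ-hydroxy enoate; the bulky non-chelating silyl ether later enforces anti cuprate addition and serves as the ring-closing oxygen.

Step 5
Reactants: 8 methyl (S,E)-4-Ar-4-[(tert-butyldimethylsilyl)oxy]but-2-enoate; 3 4-(benzyloxy)-3,5-dimethoxybenzaldehyde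
Product: 11 methyl (2R,3S,4S)-4-Ar-2-[(R)-Ar(hydroxy)methyl]-4-[(tert-butyldimethylsilyl)oxy]-3-methylbutanoate, via lithium enolate 9 (not isolated), via chlorozinc enolate 10 (not isolated)
Conditions: Me2CuLi (from MeLi, CuI), Et2O, −78 → −40 °C; ZnCl2, THF, −78 °C; then 3 (excess), −78 → −50 °C; aq. NH4Cl
Reagents that add atoms: lithium dimethylcuprate, [Li+].C[Cu-]C
Why: Me2CuLi forms a π-complex with the enoate and transfers methyl to the β-carbon (C3) through a trivalent-copper intermediate, leaving lithium enolate 9; ZnCl2 exchanges it to the less basic zinc enolate 10, which adds to 3 through a closed Zimmerman–Traxler transition state, so C3–CH3 and C4–C5 are made in one flask and no ring is closed. The closest known reaction type is the anti-selective conjugate addition of Me2CuLi to γ-alkoxy and γ-silyloxy (E)-enoates combined with aldol trapping of the cuprate-derived enolate. C3 is controlled by C2: in the reactive conformer the C–OSi bond lies perpendicular to the enoate π system and anti to the incoming copper (modified Felkin–Anh), which places methyl anti to oxygen and gives 3S from 2S; this is the one selectivity the step must deliver, and the bulky non-chelating silyl ether secures it. C4 is controlled by C3 through A(1,3) strain: the C3–H eclipses the enolate double bond and the aldehyde enters anti to the large C2 branch, which leaves the ester cis to the C3 methyl in the eventual ring (4R), the opposite of the target, so 11 is drawn with that configuration and C4 is inverted in step 7. C5 follows from the enolate geometry (oxygen–metal cis to C3 expected, hence the 4,5-syn carbinol, 5R) but does not matter, because C5 is ionised in step 6. Excess 3 absorbs methyl transfer from residual cuprate, and the low temperature suppresses retro-aldol.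

Step 6
Reactants: 11 methyl (2R,3S,4S)-4-Ar-2-[(R)-Ar(hydroxy)methyl]-4-[(tert-butyldimethylsilyl)oxy]-3-methylbutanoate
Product: 12 methyl (2R,3R,4S,5S)-2,5-bis(Ar)-4-methyloxolane-3-carboxylate
Conditions: BF3·OEt2 (0.5 equiv), CH2Cl2, −78 → −20 °C
Reagents that add atoms: none
Why: Lewis-acid ionisation of the para-alkoxybenzylic C5 carbinol and 5-exo capture of the cation by the C2 silyl ether oxygen, with loss of the silyl group, is a known cycloetherification; C2 keeps its configuration because its C–O bond is never broken, and the new C5–O bond forms trans to the C4 ester whichever carbinol epimer is used. Closing while the oxygen is still silylated avoids a free γ-hydroxy ester and hence lactonisation.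

Step 7
Reactants: 12 methyl (2R,3R,4S,5S)-2,5-bis(Ar)-4-methyloxolane-3-carboxylate
Product: 14 methyl (2R,3S,4S,5S)-2,5-bis(Ar)-4-methyloxolane-3-carboxylate, via lithium enolate 13 (not isolated)
Conditions: LiN(iPr)2, THF, −78 °C; AcOH, −78 °C
Reagents that add atoms: none
Why: Irreversible enolisation followed by kinetic protonation is a standard contra-thermodynamic epimerisation; the proton should enter from the face flanked by the C3 methyl rather than the face carrying the C5 aryl, turning the ester trans to the methyl (target C4). Ring opening of 13 by alkoxide loss should be slow because the C5–O bond lies nearly orthogonal to the enolate π system.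

Step 8
Reactants: 14 methyl (2R,3S,4S,5S)-2,5-bis(Ar)-4-methyloxolane-3-carboxylate
Product: 15 [(2R,3R,4S,5S)-2,5-bis(Ar)-4-methyloxolan-3-yl]methanol
Conditions: LiAlH4, THF, 0 °C
Reagents that add atoms: none
Why: Ester reduction by LiAlH4 is much faster than enolisation, so C4 is not eroded; benzyl ethers and the cyclic ether are inert, and the descriptor change at C4 is only a change in CIP ranking.

Step 9
Reactants: 15 [(2R,3R,4S,5S)-2,5-bis(Ar)-4-methyloxolan-3-yl]methanol
Product: 16 [(2R,3R,4S,5S)-2,5-bis(Ar)-4-methyloxolan-3-yl]methyl methanesulfonate
Conditions: MsCl, Et3N, CH2Cl2, 0 °C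
Reagents that add atoms: methanesulfonyl chloride, CS(=O)(=O)Cl
Why: Sulfonylation of a primary alcohol under basic conditions, which leave the acid-sensitive benzylic ethers untouched.

Step 10
Reactants: 16 [(2R,3R,4S,5S)-2,5-bis(Ar)-4-methyloxolan-3-yl]methyl methanesulfonate
Product: 17 (2R,3S,4S,5S)-2,5-bis(Ar)-3,4-dimethyloxolane
Conditions: LiEt3BH, THF, 0 °C → rt
Reagents that add atoms: none
Why: SN2 hydride displacement of a primary mesylate by LiEt3BH occurs at carbon without S–O cleavage and turns CH2OSO2Me into the C4 methyl, fixing the threo C3/C4 pair.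

Step 11
Reactants: 17 (2R,3S,4S,5S)-2,5-bis(Ar)-3,4-dimethyloxolane
Product: 18 (2S,3S,4S,5S)-2,5-bis(Ar)-3,4-dimethyloxolane
Conditions: BF3·OEt2 (0.2 equiv), CH2Cl2, 0 °C → rt
Reagents that add atoms: none
Why: Acid-mediated benzylic epimerisation of 2,5-diaryl-3,4-dimethyltetrahydrofurans is known: reversible ionisation lets only C2 and C5 invert, and the all-trans isomer, free of the cis C4-methyl/C5-aryl contact, is the thermodynamic sink. C3 and C4 are untouched, so enantiopurity carries through.

Step 12
Reactants: 18 (2S,3S,4S,5S)-2,5-bis(Ar)-3,4-dimethyloxolane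
Product: 19 4,4'-[(2S,3S,4S,5S)-3,4-dimethyloxolane-2,5-diyl]bis(2,6-dimethoxyphenol)
Conditions: H2 (1 atm), 10% Pd/C, EtOAc, rt
Reagents that add atoms: none
Why: Hydrogenolysis of aryl benzyl ethers over Pd/C in a neutral solvent should outpace cleavage of the ring benzylic C–O bonds if stopped at full debenzylation; it releases the bis-phenol with all four centres S.

## Compound list

1 | syringaldehyde (4-hydroxy-3,5-dimethoxybenzaldehyde) | COc1cc(C=O)cc(OC)c1O | starting material
2 | benzyl bromide | BrCc1ccccc1 | starting material
3 | 4-(benzyloxy)-3,5-dimethoxybenzaldehyde | COc1cc(C=O)cc(OC)c1OCc1ccccc1 | intermediate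
4 | methyl propiolate | C#CC(=O)OC | starting material
5 | ethyl(3-methoxy-3-oxoprop-1-yn-1-yl)zinc | CC[Zn]C#CC(=O)OC | intermediate
6 | methyl (R)-4-Ar-4-hydroxybut-2-ynoate | COc1cc([C@@H](O)C#CC(=O)OC)cc(OC)c1OCc1ccccc1 | intermediate
7 | methyl (S,E)-4-Ar-4-hydroxybut-2-enoate | COc1cc([C@@H](O)/C=C/C(=O)OC)cc(OC)c1OCc1ccccc1 | intermediate
8 | methyl (S,E)-4-Ar-4-[(tert-butyldimethylsilyl)oxy]but-2-enoate | COc1cc([C@@H](O[Si](C)(C)C(C)(C)C)/C=C/C(=O)OC)cc(OC)c1OCc1ccccc1 | intermediate
9 | lithium enolate of methyl (3S,4S)-4-Ar-4-[(tert-butyldimethylsilyl)oxy]-3-methylbutanoate (O–Li cis to C3) | COc1cc([C@@H](O[Si](C)(C)C(C)(C)C)[C@@H](C)/C=C(/OC)O[Li])cc(OC)c1OCc1ccccc1 | intermediate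
10 | chlorozinc enolate of methyl (3S,4S)-4-Ar-4-[(tert-butyldimethylsilyl)oxy]-3-methylbutanoate (O–Zn cis to C3) | COc1cc([C@@H](O[Si](C)(C)C(C)(C)C)[C@@H](C)/C=C(/OC)O[Zn]Cl)cc(OC)c1OCc1ccccc1 | intermediate
11 | methyl (2R,3S,4S)-4-Ar-2-[(R)-Ar(hydroxy)methyl]-4-[(tert-butyldimethylsilyl)oxy]-3-methylbutanoate | COc1cc([C@@H](O[Si](C)(C)C(C)(C)C)[C@@H](C)[C@@H](C(=O)OC)[C@@H](O)c2cc(OC)c(OCc3ccccc3)c(OC)c2)cc(OC)c1OCc1ccccc1 | intermediate
12 | methyl (2R,3R,4S,5S)-2,5-bis(Ar)-4-methyloxolane-3-carboxylate | COc1cc([C@H]2O[C@@H](c3cc(OC)c(OCc4ccccc4)c(OC)c3)[C@H](C(=O)OC)[C@@H]2C)cc(OC)c1OCc1ccccc1 | intermediate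
13 | lithium enolate of 12 (ester enolised at the ring carbon, other three ring centres as in 12) | COc1cc([C@H]2O[C@@H](c3cc(OC)c(OCc4ccccc4)c(OC)c3)C(=C(OC)O[Li])[C@@H]2C)cc(OC)c1OCc1ccccc1 | intermediate
14 | methyl (2R,3S,4S,5S)-2,5-bis(Ar)-4-methyloxolane-3-carboxylate | COc1cc([C@H]2O[C@@H](c3cc(OC)c(OCc4ccccc4)c(OC)c3)[C@@H](C(=O)OC)[C@@H]2C)cc(OC)c1OCc1ccccc1 | intermediate
15 | [(2R,3R,4S,5S)-2,5-bis(Ar)-4-methyloxolan-3-yl]methanol | COc1cc([C@H]2O[C@@H](c3cc(OC)c(OCc4ccccc4)c(OC)c3)[C@@H](CO)[C@@H]2C)cc(OC)c1OCc1ccccc1 | intermediate
16 | [(2R,3R,4S,5S)-2,5-bis(Ar)-4-methyloxolan-3-yl]methyl methanesulfonate | COc1cc([C@H]2O[C@@H](c3cc(OC)c(OCc4ccccc4)c(OC)c3)[C@@H](COS(C)(=O)=O)[C@@H]2C)cc(OC)c1OCc1ccccc1 | intermediate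
17 | (2R,3S,4S,5S)-2,5-bis(Ar)-3,4-dimethyloxolane (2,3-cis, 3,4-trans, 4,5-trans) | COc1cc([C@H]2O[C@@H](c3cc(OC)c(OCc4ccccc4)c(OC)c3)[C@@H](C)[C@@H]2C)cc(OC)c1OCc1ccccc1 | intermediate
18 | (2S,3S,4S,5S)-2,5-bis(Ar)-3,4-dimethyloxolane (all-trans) | COc1cc([C@H]2O[C@H](c3cc(OC)c(OCc4ccccc4)c(OC)c3)[C@@H](C)[C@@H]2C)cc(OC)c1OCc1ccccc1 | intermediate
19 | 4,4'-[(2S,3S,4S,5S)-3,4-dimethyloxolane-2,5-diyl]bis(2,6-dimethoxyphenol) | COc1cc([C@H]2O[C@H](c3cc(OC)c(O)c(OC)c3)[C@@H](C)[C@@H]2C)cc(OC)c1O | target

## Step count and least certain steps

Total: 12 steps. Longest linear sequence: 12 steps (1 → 19); 2 and 4 enter as commercial reagents and 3 is used twice.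

Step 5 (key step). The most likely failure is incomplete trapping: the enolate is protonated, or methyl is transferred from residual cuprate to 3, before the aldol occurs, because ester enolates from cuprate additions are sluggish and aggregated. A second risk is erosion of anti selectivity at C3, which would surface later as loss of enantiopurity unless the diastereomer is removed at 11 or 12.

Step 7. The most likely failure is poor facial discrimination in the protonation, returning 12, because methyl and aryl flanks differ less than the model assumes; ring opening by alkoxide loss on warming is a second risk. Fallback, from 12 back to 18, using thermodynamics instead of kinetic protonation: NaOMe in MeOH equilibrates 12 with 14; BF3·OEt2 on the mixture moves only 14 on, by C5 inversion, to the all-trans ester methyl (2S,3S,4S,5S)-2,5-bis(Ar)-4-methyloxolane-3-carboxylate F1, and recovered 12 is recycled. F1 is reduced with LiAlH4 to [(2S,3R,4S,5S)-2,5-bis(Ar)-4-methyloxolan-3-yl]methanol F2, converted to the mesylate [(2S,3R,4S,5S)-2,5-bis(Ar)-4-methyloxolan-3-yl]methyl methanesulfonate F3 and reduced with LiEt3BH to 18, which makes step 11 unnecessary.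

Step 6. The most likely failure is loss of the C4 proton from the C5 cation (dehydration to the arylidene ester), since the cation sits next to an acidic C–H; premature desilylation followed by lactonisation of the γ-hydroxy ester is the second risk. Fallback, from 11 back to 12: acetylate the carbinol (Ac2O, pyridine) to methyl (2R,3S,4S)-2-[(R)-acetoxy(Ar)methyl]-4-Ar-4-[(tert-butyldimethylsilyl)oxy]-3-methylbutanoate F4 and ionise the acetate with catalytic Me3SiOSO2CF3 in CH2Cl2 at −78 °C, so the cation forms under aprotic conditions at a temperature where elimination is slow and the silyl ether closes the ring.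

Step 2. The most likely failure is insufficient enantioface control with this electron-rich aldehyde, or oligomerisation of the propiolate under the basic zinc conditions. Fallback, from 3 and 4 back to 6: deprotonate 4 with LiN(SiMe3)2 at −78 °C to lithium 3-methoxy-3-oxoprop-1-yn-1-ide F5, add it to 3 to give racemic methyl 4-Ar-4-hydroxybut-2-ynoate F6, oxidise with MnO2 to the ynone methyl 4-Ar-4-oxobut-2-ynoate F7, and reduce F7 by asymmetric transfer hydrogenation with RuCl(p-cymene)(TsDPEN), using the antipode that gives 6, in iPrOH.

Step 11. The most likely failure is that the ring-opened benzylic cation eliminates or is captured by an aryl ring instead of re-closing, or that equilibration stalls. Fallback, from 17 back to 19, reversing the order of the last two operations: hydrogenolyse 17 first (H2, 10% Pd/C) to 4,4'-[(2R,3S,4S,5S)-3,4-dimethyloxolane-2,5-diyl]bis(2,6-dimethoxyphenol) F8, then epimerise C5 with catalytic CF3CO2H in CH2Cl2, where the free para-hydroxyl opens the ring through a quinone methide under much milder acid.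

## Further compounds

F1 | step 7 | methyl (2S,3S,4S,5S)-2,5-bis(Ar)-4-methyloxolane-3-carboxylate | COc1cc([C@H]2O[C@H](c3cc(OC)c(OCc4ccccc4)c(OC)c3)[C@@H](C(=O)OC)[C@@H]2C)cc(OC)c1OCc1ccccc1
F2 | step 7 | [(2S,3R,4S,5S)-2,5-bis(Ar)-4-methyloxolan-3-yl]methanol | COc1cc([C@H]2O[C@H](c3cc(OC)c(OCc4ccccc4)c(OC)c3)[C@@H](CO)[C@@H]2C)cc(OC)c1OCc1ccccc1
F3 | step 7 | [(2S,3R,4S,5S)-2,5-bis(Ar)-4-methyloxolan-3-yl]methyl methanesulfonate | COc1cc([C@H]2O[C@H](c3cc(OC)c(OCc4ccccc4)c(OC)c3)[C@@H](COS(C)(=O)=O)[C@@H]2C)cc(OC)c1OCc1ccccc1
F4 | step 6 | methyl (2R,3S,4S)-2-[(R)-acetoxy(Ar)methyl]-4-Ar-4-[(tert-butyldimethylsilyl)oxy]-3-methylbutanoate | COc1cc([C@@H](O[Si](C)(C)C(C)(C)C)[C@@H](C)[C@@H](C(=O)OC)[C@@H](OC(C)=O)c2cc(OC)c(OCc3ccccc3)c(OC)c2)cc(OC)c1OCc1ccccc1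
F5 | step 2 | lithium 3-methoxy-3-oxoprop-1-yn-1-ide | [Li]C#CC(=O)OC
F6 | step 2 | racemic methyl 4-Ar-4-hydroxybut-2-ynoate | COc1cc(C(O)C#CC(=O)OC)cc(OC)c1OCc1ccccc1
F7 | step 2 | methyl 4-Ar-4-oxobut-2-ynoate | COc1cc(C(=O)C#CC(=O)OC)cc(OC)c1OCc1ccccc1
F8 | step 11 | 4,4'-[(2R,3S,4S,5S)-3,4-dimethyloxolane-2,5-diyl]bis(2,6-dimethoxyphenol) | COc1cc([C@H]2O[C@@H](c3cc(OC)c(O)c(OC)c3)[C@@H](C)[C@@H]2C)cc(OC)c1O
A1 | alternative 1 | (S)-4-benzyl-3-{[(2S,3S,4S,5S)-2,5-bis(Ar)-4-methyloxolan-3-yl]carbonyl}oxazolidin-2-one | COc1cc([C@H]2O[C@H](c3cc(OC)c(OCc4ccccc4)c(OC)c3)[C@@H](C(=O)N3[C@@H](Cc4ccccc4)COC3=O)[C@@H]2C)cc(OC)c1OCc1ccccc1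
A2 | alternative 1 | trans-2,3-bis(Ar)oxirane, drawn as (2S,3S) | COc1cc([C@@H]2O[C@H]2c2cc(OC)c(OCc3ccccc3)c(OC)c2)cc(OC)c1OCc1ccccc1
A3 | alternative 1 | (S)-4-benzyl-3-[(E)-but-2-enoyl]oxazolidin-2-one | C/C=C/C(=O)N1[C@@H](Cc2ccccc2)COC1=O
A4 | alternative 2 | (2S,3S,4S,5S)-2,5-bis(Ar)-3,4-dimethyloxolane | COc1cc([C@H]2O[C@H](c3cc(OC)c(OCc4ccccc4)c(OC)c3)[C@@H](C)[C@@H]2C)cc(OC)c1OCc1ccccc1
A5 | alternative 2 | bis(1,3-dioxoisoindolin-2-yl) (3S,4S)-3,4-dimethyloxolane-2,5-dicarboxylate | O=C(ON1C(=O)c2ccccc2C1=O)C1OC(C(=O)ON2C(=O)c3ccccc3C2=O)[C@@H](C)[C@@H]1C
A6 | alternative 2 | [4-(benzyloxy)-3,5-dimethoxyphenyl]zinc chloride | COc1cc([Zn]Cl)cc(OC)c1OCc1ccccc1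
A7 | alternative 3 | (2S,3S)-2,5-bis(Ar)-3,4-dimethyl-2,3-dihydrofuran | COc1cc(C2=C(C)[C@H](C)[C@@H](c3cc(OC)c(OCc4ccccc4)c(OC)c3)O2)cc(OC)c1OCc1ccccc1
A8 | alternative 3 | [4-(benzyloxy)-3,5-dimethoxyphenyl]diazomethane | COc1cc(C=[N+]=[N-])cc(OC)c1OCc1ccccc1
A9 | alternative 3 | (E)-1-Ar-2-methylbut-2-en-1-one | C/C=C(\C)C(=O)c1cc(OC)c(OCc2ccccc2)c(OC)c1
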